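**Strategy.** The route rests on disconnecting C2–C3 of the seven-membered ring. Its cyclohept-4-enone pattern (C8 carbonyl; C4=C5 with C5 as the ring-fusion atom) is the [3,3] product of a 2-ethylidene-5-vinyl-oxolane fused to the cyclopentane at C5–C6. One thermal Claisen step turns that lactone-derived oxacycle into the carbocycle, releases the C8 ketone and leaves C4=C5 for a syn hydroboration that sets C4, C5 and the trans fusion. The precursor is a cis-fused enol ether with angular vinyl and methyl and a C11 dioxolane. Its C9 silyl ether is placed cis to the lactone arm so that it steers the vinyl addition, and C9 is corrected later by oxidation–reduction.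

Key step: step 9

Remarks:
- Atom labels are those of the target: C2 (methyl-bearing), C3, C4 (ester carbinol), C5 (fusion CH), C6 (fusion C–CH3), C7, C8 (ketone), C9 (CHOH), C10, C11 (C(OH)i-Pr). β is the face of the C6 methyl, α the opposite face. TBS = tert-butyldimethylsilyl.
- Assumption: C2 (from step 9) and C8 (from step 12) are carried as epimer mixtures. Both become sp2 in the target, so their SMILES carry no stereo label.

Step 1
Reactants: 1 2-methylcyclopentane-1,3-dione; 2 ethyl bromoacetate
Product: 3 ethyl 2-(1-methyl-2,5-dioxocyclopentyl)acetate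
Conditions: NaH, DMF, 0 → 25 °C
Reagents that add atoms: none
Why: C-alkylation of the sodium enolate of the cyclic 1,3-dione by the α-bromo ester (SN2) should build the quaternary carbon C6, the product staying achiral because its two carbonyls are enantiotopic.

Step 2
Reactants: 3 ethyl 2-(1-methyl-2,5-dioxocyclopentyl)acetate
Product: 4 ethyl 2-[(1S,2S)-2-hydroxy-1-methyl-5-oxocyclopentyl]acetate (hydroxyl cis to the acetate arm)
Conditions: Prelog-selective ketoreductase, NADP+ (cat.), i-PrOH, pH 7 phosphate buffer, 30 °C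
Reagents that add atoms: none
Why: Enzymatic desymmetrising reduction of one enantiotopic carbonyl, in the (2S,3S) sense long known for baker's-yeast-type reductases with 2-alkyl-2-methylcyclopentane-1,3-diones, should fix C6 absolutely and place the C9 hydroxyl cis to the arm, the epimer that steers step 7 (C9 is corrected in steps 11, 12 and 20).

Step 3
Reactants: 4 ethyl 2-[(1S,2S)-2-hydroxy-1-methyl-5-oxocyclopentyl]acetate
Product: 5 ethyl 2-[(1S,2S)-2-(tert-butyldimethylsilyloxy)-1-methyl-5-oxocyclopentyl]acetate
Conditions: TBSOTf, 2,6-lutidine, CH2Cl2, −78 → 0 °C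
Reagents that add atoms: tert-butyldimethylsilyl trifluoromethanesulfonate, CC(C)(C)[Si](C)(C)OS(=O)(=O)C(F)(F)F
Why: Silyl triflate protection of the hindered secondary alcohol, run at once and cold, should cap the hydroxyl before the cis γ-hydroxy ester can lactonise.

Step 4
Reactants: 5 ethyl 2-[(1S,2S)-2-(tert-butyldimethylsilyloxy)-1-methyl-5-oxocyclopentyl]acetate
Product: 6 ethyl 2-[(1S,2S,4E)-2-(tert-butyldimethylsilyloxy)-4-(dimethylaminomethylidene)-1-methyl-5-oxocyclopentyl]acetate
Conditions: t-BuOCH(NMe2)2, toluene, 80 °C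
Reagents that add atoms: tert-butoxybis(dimethylamino)methane (Bredereck's reagent), CC(C)(C)OC(N(C)C)N(C)C
Why: Bredereck aminomethylenation should occur at the only enolisable ketone α-methylene (C11), the other α-carbon being quaternary and the ester CH2 neopentyl and far less acidic.

Step 5
Reactants: 6 the enaminone from step 4
Product: 7 ethyl 2-[(1S,2S)-2-(tert-butyldimethylsilyloxy)-1-methyl-4,5-dioxocyclopentyl]acetate (1,2-dione, largely enolised at C11)
Conditions: O2, hν, tetraphenylporphyrin (cat.), CH2Cl2, −78 °C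
Reagents that add atoms: dioxygen, O=O
Why: Singlet-oxygen [2+2] addition to the enaminone C=C and dioxetane cleavage (Wasserman oxidation) should give the C11 carbonyl and DMF under neutral, cold conditions that spare the β-silyloxy group.

Step 6
Reactants: 7 the 1,2-dione from step 5
Product: 8 ethyl 2-[(7S,8S)-8-(tert-butyldimethylsilyloxy)-7-methyl-6-oxo-1,4-dioxaspiro[4.4]nonan-7-yl]acetate (C11 dioxolane, C5 ketone)
Conditions: TMSOCH2CH2OTMS, TMSOTf (cat.), CH2Cl2, −78 → −20 °C
Reagents that add atoms: 1,2-bis(trimethylsilyloxy)ethane, C[Si](C)(C)OCCO[Si](C)(C)C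
Why: Noyori acetalisation should take only the C11 carbonyl, which is flanked by a methylene, while the C5 carbonyl next to quaternary C6 stays free, as in the mono-ketalisation of camphorquinone.

Step 7
Reactants: 8 the keto ketal from step 6; 9 vinylmagnesium bromide
Product: 11 cis-fused vinyl lactone 1-ethenyl-5-methyl-6α-(tert-butyldimethylsilyloxy)-8,8-(ethylenedioxy)-2-oxabicyclo[3.3.0]octan-3-one (ring O on C5 and CH2 on C6 both α; vinyl and methyl β), via bromomagnesium tertiary alkoxide 10 (not isolated)
Conditions: LaCl3·2LiCl (cat.), THF, −78 → 25 °C; aq NH4Cl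
Reagents that add atoms: none
Why: Grignard 1,2-addition to the non-enolisable ketone should come from the β face, anti to both the C9 silyl ether and the pseudo-axial acetate arm (matched, the sense seen in additions to 17-keto steroids), so the alkoxide is cis to the arm and closes the cis-fused γ-lactone by 5-exo-trig acyl substitution; the C5 configuration only serves the ring fusion.

Step 8
Reactants: 11 the vinyl lactone from step 7; 12 1,1-dibromoethane
Product: 13 (Z)-3-ethylidene-1-ethenyl-5-methyl-6α-(tert-butyldimethylsilyloxy)-8,8-(ethylenedioxy)-2-oxabicyclo[3.3.0]octane (key-step precursor)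
Conditions: TiCl4, TMEDA, Zn, PbCl2 (cat.), THF, 25 °C
Reagents that add atoms: none
Why: Takai–Utimoto alkylidenation of the lactone carbonyl by the zinc/titanium ethylidene carbenoid should give the Z enol ether, with TMEDA buffering the Lewis acid so that ketal and silyl ether survive.

Step 9
Reactants: 13 the (Z)-ethylidene enol ether from step 8
Product: 14 2,6-dimethyl-9α-(tert-butyldimethylsilyloxy)-11,11-(ethylenedioxy)bicyclo[5.3.0]dec-4-en-8-one (target atom labels; C2 epimers)
Conditions: degassed o-xylene, K2CO3 (trace), sealed tube, 170 °C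
Reagents that add atoms: none
Why: A concerted suprafacial [3,3]-sigmatropic (Claisen) shift of the allyl vinyl ether C2=C8–O–C5–C4=C3, held in a boat-like transition state by the oxolane, should form C2–C3 as O–C5 breaks and release the C8 carbonyl. The closest known reaction is the thermal rearrangement of 2-methylene- and 2-alkylidene-5-vinyltetrahydrofurans to cyclohept-4-enones. The seven-membered carbocycle closes by ring expansion: the five-membered oxacycle gives up its oxygen as the carbonyl and takes in C3 and C4, the boat giving the cis ring alkene C4=C5. The only new stereocentre, C2, follows from the Z enol ether and the boat but is irrelevant because it is epimerisable and later sp2, and C6 and C9 are untouched. The step needs periselectivity over ionisation of the tertiary allylic C5–O bond; acid-free non-polar conditions, the electron-withdrawing ketal next to C5 and the lack of β-hydrogens on C6 and C11 all disfavour the cationic and elimination paths.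

Step 10
Reactants: 14 the Claisen product from step 9
Product: 15 9α-hydroxy-2,6-dimethyl-11,11-(ethylenedioxy)bicyclo[5.3.0]dec-4-en-8-one
Conditions: TBAF, THF, 25–40 °C
Reagents that add atoms: none
Why: Fluoride desilylation should free the C9 carbinol, whose steering role ended with step 7.

Step 11
Reactants: 15 the 9α-hydroxy ketone from step 10
Product: 16 2,6-dimethyl-11,11-(ethylenedioxy)bicyclo[5.3.0]dec-4-ene-8,9-dione
Conditions: Dess–Martin periodinane, NaHCO3, CH2Cl2, 25 °C
Reagents that add atoms: none
Why: Dess–Martin oxidation should erase the α-configured C9 centre under neutral conditions that leave the allylic ketal and the 1,4-diketone intact.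

Step 12
Reactants: 16 the 8,9-dione from step 11
Product: 17 2,6-dimethyl-11,11-(ethylenedioxy)bicyclo[5.3.0]dec-4-ene-8,9β-diol (C8 epimers)
Conditions: NaBH4, MeOH, −20 → 0 °C
Reagents that add atoms: none
Why: Borohydride should attack the C9 cyclopentanone from the α face, anti to the angular C6 methyl (as in Hajos–Parrish and 17-keto steroid reductions), giving the 9β-ol whose silyl ether later sits equatorial and clear of the α face, while the C8 ketone is reduced as well.

Step 13
Reactants: 17 the 8,9β-diol from step 12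
Product: 18 8,9β-bis(tert-butyldimethylsilyloxy)-2,6-dimethyl-11,11-(ethylenedioxy)bicyclo[5.3.0]dec-4-ene
Conditions: TBSOTf, 2,6-lutidine, CH2Cl2, 0 °C
Reagents that add atoms: tert-butyldimethylsilyl trifluoromethanesulfonate, CC(C)(C)[Si](C)(C)OS(=O)(=O)C(F)(F)F
Why: Silyl triflate should protect both hindered secondary alcohols, so that no carbonyl or O–H is left for borane in step 14.

Step 14
Reactants: 18 the bis-silyl ether from step 13
Product: 20 trans-fused 4α-hydroxy-5α-H-8,9β-bis(tert-butyldimethylsilyloxy)-2,6-dimethyl-11,11-(ethylenedioxy)bicyclo[5.3.0]decane, via C4 alkylborane 19 (not isolated)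
Conditions: BH3·THF, THF, 0 → 25 °C; then NaOH, H2O2, 0 °C
Reagents that add atoms: borane–tetrahydrofuran, B.C1CCOC1; hydrogen peroxide, OO
Why: Hydroboration–oxidation should add boron to the less substituted C4 and hydrogen to C5, syn and from the α face anti to the C6 methyl (the C11 ketal shows the same oxygen to both faces, as in hydroborations of 7a-methylhexahydroindenes to trans-hydrindanols), and C–B oxidation with retention then gives the 4α-ol, the 5α-H and the trans ring fusion.

Step 15
Reactants: 20 the C4 alcohol from step 14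
Product: 21 4α-hydroxy-8,9β-bis(tert-butyldimethylsilyloxy)-2,6-dimethylbicyclo[5.3.0]decan-11-one (trans-fused)
Conditions: PPTS, acetone–H2O (9:1), 50 °C
Reagents that add atoms: water, O
Why: Mild acid hydrolysis of the dioxolane should unveil the C11 ketone, the buffered conditions being too weak to cleave the silyl ethers, dehydrate the β-hydroxy ketone or epimerise C5.

Step 16
Reactants: 21 the C11 ketone from step 15; 22 isopropylmagnesium chloride
Product: 23 8,9β-bis(tert-butyldimethylsilyloxy)-2,6-dimethyl-11α-isopropylbicyclo[5.3.0]decane-4α,11β-diol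
Conditions: CeCl3, THF, −78 → 0 °C (3–4 equiv of 22)
Reagents that add atoms: none
Why: The Imamoto organocerium reagent should add from the α face, because the β face is blocked by the 1,3-syn-axial C6 methyl and the 9β-silyl ether is equatorial, giving the 11β-ol, while cerium suppresses enolisation and β-hydride reduction and the C4 alkoxide cannot eliminate.

Step 17
Reactants: 23 the diol from step 16; 24 4-acetoxybenzoyl chloride
Product: 25 C4 4-acetoxybenzoate of 23 (C11 tertiary alcohol free)
Conditions: Et3N, DMAP, CH2Cl2, 25–40 °C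
Reagents that add atoms: none
Why: DMAP-catalysed acylation should take the secondary C4 hydroxyl and leave the tertiary C11 hydroxyl, the acid chloride being far more reactive than the aryl acetate it carries.

Step 18
Reactants: 25 the ester from step 17
Product: 26 C4 4-acetoxybenzoate of 2,6-dimethyl-11α-isopropylbicyclo[5.3.0]decane-4α,8,9β,11β-tetrol (8-, 9- and 11-hydroxyls free)
Conditions: HF·pyridine, THF, 0 → 25 °C
Reagents that add atoms: none
Why: HF·pyridine should cleave both alkyl silyl ethers and leave the aryl acetate, the benzoate and the tertiary alcohol untouched.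

Step 19
Reactants: 26 the triol ester from step 18
Product: 28 C4 4-acetoxybenzoate of 4α,11β-dihydroxy-2,6-dimethyl-11α-isopropylbicyclo[5.3.0]dec-2-ene-8,9-dione (C2=C3 enone; C9 ketone), via saturated 8,9-diketone 27 (not isolated)
Conditions: IBX, 4-methoxypyridine N-oxide, DMSO, 25 °C
Reagents that add atoms: none
Why: IBX should oxidise both secondary alcohols and, as its N-oxide complex at room temperature, dehydrogenate the C8 ketone; only C2–C3 can be desaturated, since C7 is neopentyl next to quaternary C6 and the C9 ketone has no β-hydrogen on C11, and the tertiary alcohol is inert.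

Step 20
Reactants: 28 the enone–ketone from step 19
Product: 30 CNP0199397.1, via target aryl acetate 29 (not isolated)
Conditions: NaBH4, MeOH–CH2Cl2, −40 °C; then K2CO3, MeOH, 0 °C
Reagents that add atoms: none
Why: Borohydride should reduce the saturated cyclopentanone in preference to the conjugated, α-methylated cycloheptenone (the Hajos–Parrish ketone and androstenedione-to-testosterone selectivity) from the α face anti to the C6 methyl, setting the 9β-ol, after which carbonate methanolysis removes the aryl acetate much faster than the hindered benzoate.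

**Compound list**

1 | 2-methylcyclopentane-1,3-dione | CC1C(=O)CCC1=O | starting material
2 | ethyl bromoacetate | CCOC(=O)CBr | starting material
3 | ethyl 2-(1-methyl-2,5-dioxocyclopentyl)acetate | CCOC(=O)CC1(C)C(=O)CCC1=O | intermediate
4 | ethyl 2-[(1S,2S)-2-hydroxy-1-methyl-5-oxocyclopentyl]acetate | CCOC(=O)C[C@@]1(C)[C@@H](O)CCC1=O | intermediate
5 | ethyl 2-[(1S,2S)-2-(tert-butyldimethylsilyloxy)-1-methyl-5-oxocyclopentyl]acetate | CCOC(=O)C[C@@]1(C)[C@@H](O[Si](C)(C)C(C)(C)C)CCC1=O | intermediate
6 | ethyl 2-[(1S,2S,4E)-2-(tert-butyldimethylsilyloxy)-4-(dimethylaminomethylidene)-1-methyl-5-oxocyclopentyl]acetate | CCOC(=O)C[C@@]1(C)[C@@H](O[Si](C)(C)C(C)(C)C)C/C(=C\N(C)C)C1=O | intermediate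
7 | ethyl 2-[(1S,2S)-2-(tert-butyldimethylsilyloxy)-1-methyl-4,5-dioxocyclopentyl]acetate | CCOC(=O)C[C@@]1(C)[C@@H](O[Si](C)(C)C(C)(C)C)CC(=O)C1=O | intermediate
8 | ethyl 2-[(7S,8S)-8-(tert-butyldimethylsilyloxy)-7-methyl-6-oxo-1,4-dioxaspiro[4.4]nonan-7-yl]acetate | CCOC(=O)C[C@@]1(C)[C@@H](O[Si](C)(C)C(C)(C)C)CC2(OCCO2)C1=O | intermediate
9 | vinylmagnesium bromide | C=C[Mg]Br | starting material
10 | bromomagnesium alkoxide of the C5 vinyl carbinol (vinyl β, O α) | CCOC(=O)C[C@@]1(C)[C@@H](O[Si](C)(C)C(C)(C)C)CC2(OCCO2)[C@]1(O[Mg]Br)C=C | intermediate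
11 | cis-fused 1-ethenyl-5-methyl-6α-(tert-butyldimethylsilyloxy)-8,8-(ethylenedioxy)-2-oxabicyclo[3.3.0]octan-3-one | O=C1O[C@@]2(C=C)[C@@](C)(C1)[C@@H](O[Si](C)(C)C(C)(C)C)CC23OCCO3 | intermediate
12 | 1,1-dibromoethane | CC(Br)Br | starting material
13 | (Z)-3-ethylidene-1-ethenyl-5-methyl-6α-(tert-butyldimethylsilyloxy)-8,8-(ethylenedioxy)-2-oxabicyclo[3.3.0]octane (key-step precursor) | C/C=C1\O[C@@]2(C=C)[C@@](C)(C1)[C@@H](O[Si](C)(C)C(C)(C)C)CC23OCCO3 | intermediate
14 | 2,6-dimethyl-9α-(tert-butyldimethylsilyloxy)-11,11-(ethylenedioxy)bicyclo[5.3.0]dec-4-en-8-one (key-step product) | CC1CC=C2C3(OCCO3)C[C@H](O[Si](C)(C)C(C)(C)C)[C@]2(C)CC1=O | intermediate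
15 | 9α-hydroxy-2,6-dimethyl-11,11-(ethylenedioxy)bicyclo[5.3.0]dec-4-en-8-one | CC1CC=C2C3(OCCO3)C[C@H](O)[C@]2(C)CC1=O | intermediate
16 | 2,6-dimethyl-11,11-(ethylenedioxy)bicyclo[5.3.0]dec-4-ene-8,9-dione | CC1CC=C2C3(OCCO3)CC(=O)[C@]2(C)CC1=O | intermediate
17 | 2,6-dimethyl-11,11-(ethylenedioxy)bicyclo[5.3.0]dec-4-ene-8,9β-diol | CC1CC=C2C3(OCCO3)C[C@@H](O)[C@]2(C)CC1O | intermediate
18 | 8,9β-bis(tert-butyldimethylsilyloxy)-2,6-dimethyl-11,11-(ethylenedioxy)bicyclo[5.3.0]dec-4-ene | CC1CC=C2C3(OCCO3)C[C@@H](O[Si](C)(C)C(C)(C)C)[C@]2(C)CC1O[Si](C)(C)C(C)(C)C | intermediate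
19 | C4α alkylborane of 18 (5α-H) | CC1C[C@H](B)[C@@H]2[C@@](C)(CC1O[Si](C)(C)C(C)(C)C)[C@H](O[Si](C)(C)C(C)(C)C)CC23OCCO3 | intermediate
20 | trans-fused 4α-hydroxy-8,9β-bis(tert-butyldimethylsilyloxy)-2,6-dimethyl-11,11-(ethylenedioxy)bicyclo[5.3.0]decane | CC1C[C@H](O)[C@@H]2[C@@](C)(CC1O[Si](C)(C)C(C)(C)C)[C@H](O[Si](C)(C)C(C)(C)C)CC23OCCO3 | intermediate
21 | 4α-hydroxy-8,9β-bis(tert-butyldimethylsilyloxy)-2,6-dimethylbicyclo[5.3.0]decan-11-one | CC1C[C@H](O)[C@@H]2[C@@](C)(CC1O[Si](C)(C)C(C)(C)C)[C@H](O[Si](C)(C)C(C)(C)C)CC2=O | intermediate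
22 | isopropylmagnesium chloride | CC(C)[Mg]Cl | starting material
23 | 8,9β-bis(tert-butyldimethylsilyloxy)-2,6-dimethyl-11α-isopropylbicyclo[5.3.0]decane-4α,11β-diol | CC1C[C@H](O)[C@@H]2[C@@](C)(CC1O[Si](C)(C)C(C)(C)C)[C@H](O[Si](C)(C)C(C)(C)C)C[C@@]2(O)C(C)C | intermediate
24 | 4-acetoxybenzoyl chloride | CC(=O)Oc1ccc(cc1)C(Cl)=O | starting material
25 | C4 4-acetoxybenzoate of 23 | CC1C[C@H](OC(=O)c2ccc(OC(C)=O)cc2)[C@@H]3[C@@](C)(CC1O[Si](C)(C)C(C)(C)C)[C@H](O[Si](C)(C)C(C)(C)C)C[C@@]3(O)C(C)C | intermediate
26 | C4 4-acetoxybenzoate with free 8-, 9β- and 11β-hydroxyls | CC1C[C@H](OC(=O)c2ccc(OC(C)=O)cc2)[C@@H]3[C@@](C)(CC1O)[C@H](O)C[C@@]3(O)C(C)C | intermediate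
27 | saturated 8,9-diketone of 26 | CC1C[C@H](OC(=O)c2ccc(OC(C)=O)cc2)[C@@H]3[C@@](C)(CC1=O)C(=O)C[C@@]3(O)C(C)C | intermediate
28 | C2=C3 enone with C9 ketone, C4 4-acetoxybenzoate | CC1=C[C@H](OC(=O)c2ccc(OC(C)=O)cc2)[C@@H]3[C@@](C)(CC1=O)C(=O)C[C@@]3(O)C(C)C | intermediate
29 | aryl acetate of the target (9β-ol) | CC1=C[C@H](OC(=O)c2ccc(OC(C)=O)cc2)[C@@H]3[C@@](C)(CC1=O)[C@H](O)C[C@@]3(O)C(C)C | intermediate
30 | CNP0199397.1 | CC1=C[C@H](OC(=O)c2ccc(O)cc2)[C@@H]2[C@@](C)(CC1=O)[C@H](O)C[C@@]2(O)C(C)C | target

**Total step count:** 20. **Longest linear sequence:** 20 steps (1 → 30).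

**Steps most likely to fail**

Step 9. At 170 °C, ionisation of the tertiary allylic C5–O bond or acid-catalysed migration of the enol ether double bond into the ring could outrun the sigmatropic shift. The fallback sets out from 13 and makes the same bond under organoaluminium promotion: triisobutylaluminium (CH2Cl2, −78 → 25 °C) binds the ring oxygen, triggers the rearrangement below room temperature and reduces the aluminium-bound ketone by β-hydride transfer, giving the 8-hydroxy-9α-silyloxy bicyclo[5.3.0]dec-4-ene F1. TBAF then gives the 8,9α-diol F2, and Dess–Martin oxidation of both carbinols comes back to the route at 16.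

Step 8. Alkylidenation of the neopentyl lactone carbonyl could stall or be diverted into reductive ring opening by the low-valent metals. The fallback sets out from 11 and moves the C2 methyl to a later enolate alkylation: Petasis or Tebbe methylenation gives the 3-methylene oxolane F3, whose thermal Claisen rearrangement gives the C2-unsubstituted cyclohept-4-enone F4. Kinetic deprotonation with LDA at C2 (the C7 methylene is neopentyl) and methylation with iodomethane come back to the route at 14.

Step 16. The secondary organometallic could enolise the hindered ketone or reduce it by β-hydride transfer instead of adding. The fallback sets out from 21 and uses an sp2 nucleophile without β-hydrogens: 2-propenyllithium with CeCl3 (THF, −78 °C) gives the 11α-isopropenyl-11β-carbinol F5, and hydrogenation (H2, Pd/C, EtOAc) comes back to the route at 23.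

**Further compounds**

F1 | step 9 | 8-hydroxy-9α-(tert-butyldimethylsilyloxy)-2,6-dimethyl-11,11-(ethylenedioxy)bicyclo[5.3.0]dec-4-ene | CC1CC=C2C3(OCCO3)C[C@H](O[Si](C)(C)C(C)(C)C)[C@]2(C)CC1O
F2 | step 9 | 2,6-dimethyl-11,11-(ethylenedioxy)bicyclo[5.3.0]dec-4-ene-8,9α-diol | CC1CC=C2C3(OCCO3)C[C@H](O)[C@]2(C)CC1O
F3 | step 8 | 3-methylene-1-ethenyl-5-methyl-6α-(tert-butyldimethylsilyloxy)-8,8-(ethylenedioxy)-2-oxabicyclo[3.3.0]octane | C=C1O[C@@]2(C=C)[C@@](C)(C1)[C@@H](O[Si](C)(C)C(C)(C)C)CC23OCCO3
F4 | step 8 | 6-methyl-9α-(tert-butyldimethylsilyloxy)-11,11-(ethylenedioxy)bicyclo[5.3.0]dec-4-en-8-one | C1CC=C2C3(OCCO3)C[C@H](O[Si](C)(C)C(C)(C)C)[C@]2(C)CC1=O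
F5 | step 16 | 8,9β-bis(tert-butyldimethylsilyloxy)-2,6-dimethyl-11α-(prop-1-en-2-yl)bicyclo[5.3.0]decane-4α,11β-diol | CC1C[C@H](O)[C@@H]2[C@@](C)(CC1O[Si](C)(C)C(C)(C)C)[C@H](O[Si](C)(C)C(C)(C)C)C[C@@]2(O)C(C)=C
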